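All runs are calculated from invented constants.

Early on the intermediate jumped: Saturday's flask held 55.8% of it after 0.833 h, while Sunday's flask needed 12.0 h to show 26.1% of product. So I read a quick, balanced binding of substrate to partner, and a slow drain from intermediate to product.

| setting | Monday's | Saturday's | Sunday's | spring | midnight | dawn | noon |
|---|---|---|---|---|---|---|---|
| substrate | 10 mM | 10 mM | 10 mM | 10 mM | 10 mM | 10 mM | 10 mM |
| partner | 50 mM | 70 mM | 110 mM | 50.0 mM | 50.0 mM | 50.0 mM | 50.0 mM (fed, over 12.0 h) |
| remark | run made earlier | run made earlier | run made earlier | a closed flask charged with all of it at once and left for 15 h | a single well-mixed tank run continuously and read at steady state, 15 h in it on average | one stirred flow tank at steady state, fed with the mixture as stated, mean residence time 75.0 h | all but partner at the start; partner goes in evenly over 12.0 h, the run ends at 15 h |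
| time |  |  |  | 15 h |  |  | 15 h |

| run | time / h | intermediate / % | product / % |
|---|---|---|---|
| Monday's | 2.50 | 59.3 | 3.7 |
| Monday's | 5.00 | 57.9 | 9.9 |
| Monday's | 8.00 | 52.8 | 13.1 |
| Monday's | 10.0 | 52.5 | 15.8 |
| Monday's | 12.0 | 50.8 | 19.8 |
| Monday's | 15.0 | 46.5 | 28.1 |
| Saturday's | 0.833 | 55.8 | 1.5 |
| Saturday's | 2.50 | 67.9 | 5.2 |
| Saturday's | 4.00 | 65.8 | 8.7 |
| Saturday's | 6.00 | 62.8 | 12.4 |
| Saturday's | 10.0 | 55.9 | 21.5 |
| Saturday's | 12.0 | 55.3 | 22.9 |
| Sunday's | 2.00 | 76.0 | 3.8 |
| Sunday's | 4.00 | 71.6 | 9.1 |
| Sunday's | 6.00 | 69.2 | 16.0 |
| Sunday's | 8.00 | 64.7 | 17.7 |
| Sunday's | 10.0 | 61.5 | 22.6 |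
| Sunday's | 12.0 | 58.5 | 26.1 |

(each reading ± 1 percentage point)

1. the set-up with the highest amount of intermediate at the outlet or at the end, in percent of the substrate put in ("none" if the first two lie within 2 percentage points) (spring / midnight / dawn / noon / none)
2. amount of intermediate at the outlet or at the end, in percent of the substrate put in, spring
3. amount of intermediate at the outlet or at the end, in percent of the substrate put in, midnight
4. amount of intermediate at the outlet or at the end, in percent of the substrate put in, dawn
5. amount of intermediate at the outlet or at the end, in percent of the substrate put in, noon

- the stated concentrations are those of everything mixed, before any reaction; amounts are the same in each set-up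
- the numbers in the tables scatter by 1 percentage point (one standard deviation)
- the feed brings no volume worth counting
- the earlier runs were made in a closed, stirred flask

Substrate is the limiting reagent, its charge being smaller than the partner's. I took the free partner as the concentration to follow, and counted one partner held in each intermediate and each product:

c(partner) = charge − c(intermediate) − c(product)

K = c(intermediate) / (c(substrate) · c(partner))

Saturday's last row gives K = 0.0408 /mM. Monday's last row leaves c(partner) = 42.5 mM, so

s = K·c(partner) / (1 + K·c(partner)) = 63.4%

This bound share is the part of the substrate not yet product that sits as intermediate. Sunday's product over its mean intermediate and time gives a drain constant d = 0.0323 /h. In percent of substrate, I then reckoned: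

closed flask: intermediate = s · exp(−d·s·t)

tank: intermediate = s / (1 + d·s·τ)

Time first: spring has Monday's charge, and the closed line gives 46.6%. Turning to a tank, midnight gives 48.5%, though this counts binding as caught up. Lengthening the stay, dawn gives 25.0%. Feeding partner slowly, noon has about half the free partner during the feed, so its share there is 46.5%, and the drain gives 49.8%. That is more than spring, but it lies 1.3 percentage points above midnight, inside the margin.

The forecast stands further from my reckoning at midnight than at any other set-up. It gave 46.5%, 45.5%, 24% and 50.5% for spring, midnight, dawn and noon, and chose noon, “so less drains away”. It lowered midnight “because of the lag”, and I accepted that.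

The flasks gave 46.7%, 46.1%, 27.8% and 51.3% in the same order, and the best was noon.

    released group → by-product carried off (k = 0.0590 /h)
    substrate + partner ⇌ intermediate (K = 40.0 /M, k = 20.0 /M/h)
    intermediate ⇌ product + released group (K = 0.00830 M, k = 0.0340 /h)

In spring 86% of the partner stood free at the end, which puts the bound share at 63.6%; the flask held 62.6% of its substrate and intermediate as intermediate. The neighbouring flask, spring with 12 mM of partner, kept 72% of its charge free, which is 8.66 mM. By my reckoning its bound share came to 26.1%, and the closed line gave 23.0%. That flask held 22.2% intermediate, with 66.6% of the substrate still unbound.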